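**Retrosynthetic overview**
- The strategy rests on the C3′=C4′ bond of each N-acyl-5,6-dihydropyridin-2(1H)-one ring (N1′–C2′(=O)–C3′=C4′–C5′–C6′) carried by the acyl carbons on cyclobutane C1 and C3. This enimide Michael acceptor is cut in both rings by twofold ring-closing metathesis, giving the bis[N-acryloyl-N-(but-3-enyl)] imide.
- The imide is disconnected at the two acryloyl C–N bonds (acryloyl chloride) and the two amide C–N bonds (but-3-en-1-amine), giving the α-truxillic-type diacid.
- The cyclobutane (bonds C1–C4 and C2–C3, all four stereocentres) comes from lattice-controlled head-to-tail [2+2] photodimerisation of (E)-3,4-dimethoxycinnamic acid. This is preferred to twofold decarboxylative arylation of the maleic anhydride photodimer, where each radical carbon has one ester neighbour on either face, so the trans aryl/aryl relation would be uncontrolled.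
- Ring order: cyclobutane first (step 1); the two six-membered enelactam rings together and last (step 4).

Key step: step 4

Remark: the target is the centrosymmetric α-truxillic (1α,2α,3β,4β) array and is therefore achiral (meso); the "single enantiomer" is this one meso diastereomer, so only relative configuration has to be controlled.
Assumption: 1 is irradiated in its head-to-tail (α-type, inversion-related pairs) crystal packing, the form expected on crystallisation from ethanol.

**Step 1**
Reactants: 1 (E)-3,4-dimethoxycinnamic acid (two molecules)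
Product: 2 (1α,2α,3β,4β)-2,4-bis(3,4-dimethoxyphenyl)cyclobutane-1,3-dicarboxylic acid (α-truxillic type, centrosymmetric: aryls trans, carboxyls trans, each CO2H cis to one aryl and trans to the other)
Conditions: hν (365 nm LED or Pyrex-filtered medium-pressure Hg lamp), finely ground crystals (from EtOH) as a stirred aqueous slurry, rt; unreacted 1 removed by trituration and recycled
Reagents that add atoms: none
Why: Topochemical [2+2] photodimerisation (Schmidt's rule): in the α-type crystal the E-acid lies in head-to-tail pairs related by an inversion centre with parallel C=C bonds about 4 Å apart, so Cα joins Cβ′ and Cβ joins Cα′ suprafacially and all four stereocentres are set at once by the lattice symmetry and the retained E geometry of each alkene.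

**Step 2**
Reactants: 2 (1α,2α,3β,4β)-2,4-bis(3,4-dimethoxyphenyl)cyclobutane-1,3-dicarboxylic acid; 3 but-3-en-1-amine
Product: 5 (1α,2α,3β,4β)-N1,N3-di(but-3-en-1-yl)-2,4-bis(3,4-dimethoxyphenyl)cyclobutane-1,3-dicarboxamide, via (1α,2α,3β,4β)-2,4-bis(3,4-dimethoxyphenyl)cyclobutane-1,3-dicarbonyl dichloride 4 (not isolated)
Conditions: (COCl)2, DMF (cat.), CH2Cl2, 0 °C → rt, evaporate; then 3 (2.4 equiv), aq. K2CO3, CH2Cl2, 0 °C → rt
Reagents that add atoms: but-3-en-1-amine (3), NCCC=C; oxalyl chloride, O=C(Cl)C(=O)Cl (gives only the two Cl of 4; no atom of it remains in 5)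
Why: Vilsmeier-catalysed acid chloride formation followed by Schotten–Baumann acylation of the primary amine; the carbonate stays in the aqueous phase, so no ketene forms from the acid chloride and the two α-stereocentres are retained.

**Step 3**
Reactants: 5 (1α,2α,3β,4β)-N1,N3-di(but-3-en-1-yl)-2,4-bis(3,4-dimethoxyphenyl)cyclobutane-1,3-dicarboxamide; 6 acryloyl chloride
Product: 8 (1α,2α,3β,4β)-N1,N3-diacryloyl-N1,N3-di(but-3-en-1-yl)-2,4-bis(3,4-dimethoxyphenyl)cyclobutane-1,3-dicarboxamide, via dilithium bis(amidate) of 5 7 (not isolated)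
Conditions: n-BuLi (2.05 equiv), THF, −78 → −30 °C; then 6 (2.6 equiv, freshly distilled), −78 °C; aq. NH4Cl at −78 °C
Reagents that add atoms: acryloyl chloride (6), C=CC(=O)Cl; n-butyllithium, [Li]CCCC (gives only the Li of 7)
Why: N-Acylation of a lithium amidate by an acid chloride (imide synthesis): the base removes only the two N–H protons, which are far more acidic than the cyclobutane α-C–H, the hard amidate attacks the acyl chloride carbonyl rather than the β-carbon at −78 °C, any O-acyl isoimide converges on the imide by 1,3-acyl shift, and no stereocentre is touched.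

**Step 4**
Reactants: 8 (1α,2α,3β,4β)-N1,N3-diacryloyl-N1,N3-di(but-3-en-1-yl)-2,4-bis(3,4-dimethoxyphenyl)cyclobutane-1,3-dicarboxamide
Product: 10 1,1′-{[(1α,2α,3β,4β)-2,4-bis(3,4-dimethoxyphenyl)cyclobutane-1,3-diyl]dicarbonyl}bis(5,6-dihydropyridin-2(1H)-one) (CNP0199212.1), via rac-N-acryloyl-N-(but-3-en-1-yl)-2,4-bis(3,4-dimethoxyphenyl)-3-[(2-oxo-5,6-dihydropyridin-1(2H)-yl)carbonyl]cyclobutane-1-carboxamide 9 (not isolated)
Conditions: Grubbs II (2 × 5 mol%), 1,4-benzoquinone (20 mol%), degassed CH2Cl2 (0.005 M), 40 °C; ethyl vinyl ether quench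
Reagents that add atoms: none
Why: Chauvin olefin metathesis: the ruthenium benzylidene exchanges with the terminal but-3-enyl CH=CH2 of one arm, the new alkylidene adds across the acryloyl C=C on the same nitrogen to give a ruthenacyclobutane, and cycloreversion releases the lactam C3′=C4′ bond and Ru=CH2, which gives up ethylene on the next turnover, the second arm closing in the same way through triene 9. The closest known reaction type is the ring-closing metathesis of N-acyl-N-(but-3-enyl)acrylamides to N-acyl-5,6-dihydropyridin-2(1H)-ones. Each ring closes as a six-membered ring by RCM between C3′ (acryloyl α-carbon) and C4′ (internal butenyl carbon), the new alkene being endocyclic and necessarily Z. No stereocentre is formed, and the four cyclobutane centres from step 1 are untouched because the medium is neutral and aprotic. The step needs chemoselectivity for intra-arm six-ring closure over cross-arm or intermolecular metathesis and over Ru–H isomerisation of the butenyl chain; the first is secured by both alkenes of a pair sitting on one imide nitrogen while the two arms lie on opposite faces of the cyclobutane, helped by high dilution, and the second by benzoquinone. The conjugated, cis-disubstituted product alkene is a poor metathesis partner, so the reaction should stop at the bis(enelactam).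

**Compound list**
1 | (E)-3,4-dimethoxycinnamic acid | COc1ccc(/C=C/C(=O)O)cc1OC | starting material
2 | (1α,2α,3β,4β)-2,4-bis(3,4-dimethoxyphenyl)cyclobutane-1,3-dicarboxylic acid | COc1ccc([C@H]2[C@H](C(=O)O)[C@H](c3ccc(OC)c(OC)c3)[C@H]2C(=O)O)cc1OC | intermediate
3 | but-3-en-1-amine | NCCC=C | starting material
4 | (1α,2α,3β,4β)-2,4-bis(3,4-dimethoxyphenyl)cyclobutane-1,3-dicarbonyl dichloride | COc1ccc([C@H]2[C@H](C(=O)Cl)[C@H](c3ccc(OC)c(OC)c3)[C@H]2C(=O)Cl)cc1OC | intermediate (not isolated)
5 | (1α,2α,3β,4β)-N1,N3-di(but-3-en-1-yl)-2,4-bis(3,4-dimethoxyphenyl)cyclobutane-1,3-dicarboxamide | COc1ccc([C@H]2[C@H](C(=O)NCCC=C)[C@H](c3ccc(OC)c(OC)c3)[C@H]2C(=O)NCCC=C)cc1OC | intermediate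
6 | acryloyl chloride | C=CC(=O)Cl | starting material
7 | dilithium bis(amidate) of 5 | [Li+].[Li+].COc1ccc([C@H]2[C@H](C(=O)[N-]CCC=C)[C@H](c3ccc(OC)c(OC)c3)[C@H]2C(=O)[N-]CCC=C)cc1OC | intermediate (not isolated)
8 | (1α,2α,3β,4β)-N1,N3-diacryloyl-N1,N3-di(but-3-en-1-yl)-2,4-bis(3,4-dimethoxyphenyl)cyclobutane-1,3-dicarboxamide | COc1ccc([C@H]2[C@H](C(=O)N(CCC=C)C(=O)C=C)[C@H](c3ccc(OC)c(OC)c3)[C@H]2C(=O)N(CCC=C)C(=O)C=C)cc1OC | intermediate
9 | mono-cyclised triene (racemic, one enantiomer drawn): N-acryloyl-N-(but-3-en-1-yl)-2,4-bis(3,4-dimethoxyphenyl)-3-[(2-oxo-5,6-dihydropyridin-1(2H)-yl)carbonyl]cyclobutane-1-carboxamide | COc1ccc([C@H]2[C@H](C(=O)N3CCC=CC3=O)[C@H](c3ccc(OC)c(OC)c3)[C@H]2C(=O)N(CCC=C)C(=O)C=C)cc1OC | intermediate (not isolated)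
10 | 1,1′-{[(1α,2α,3β,4β)-2,4-bis(3,4-dimethoxyphenyl)cyclobutane-1,3-diyl]dicarbonyl}bis(5,6-dihydropyridin-2(1H)-one), CNP0199212.1 | COc1ccc([C@H]2[C@H](C(=O)N3CCC=CC3=O)[C@H](c3ccc(OC)c(OC)c3)[C@H]2C(=O)N2CCC=CC2=O)cc1OC | target

**Total step count:** 4
**Longest linear sequence:** 4 steps (1 → 2 → 5 → 8 → 10)

**Steps most likely to fail**

Step 4 (key step). The twofold closure may stall after the first ring through chelation of the alkylidene by the imide carbonyls. It may also be diverted by Ru–H migration of the butenyl double bond, or by cross-metathesis between molecules, which gives oligomers. The fallback makes the same C3′=C4′ bond by metathesis on the free arm before it is attached to the cyclobutane. Compounds 3 and 6 (Et3N, CH2Cl2, 0 °C) should give N-(but-3-en-1-yl)acrylamide F1. Ring-closing metathesis of this (Grubbs II, CH2Cl2, reflux) should give 5,6-dihydropyridin-2(1H)-one F2, which is also a commercial compound should the secondary amide close sluggishly. Its lithium salt (n-BuLi, THF, −78 °C) would then be acylated twice by the diacid dichloride 4, prepared from 2 as in the first stage of step 2. This fallback sets out from 4 and comes back to the route at the target 10.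

Step 3. The amidate may add in aza-Michael fashion to acryloyl chloride or to the acrylimide already formed, starting anionic oligomerisation. Acylation may also stop after one arm through aggregation of the dilithium salt. The fallback introduces the acryloyl group in masked form. The dilithium salt of 5 (n-BuLi, THF, −78 °C) would be acylated with 3-chloropropanoyl chloride to give (1α,2α,3β,4β)-N1,N3-di(but-3-en-1-yl)-N1,N3-bis(3-chloropropanoyl)-2,4-bis(3,4-dimethoxyphenyl)cyclobutane-1,3-dicarboxamide F3, which is not a Michael acceptor. Et3N (CH2Cl2, 0 °C → rt) should then eliminate HCl from both arms by E1cB to unveil the two acrylimides. This fallback sets out from 5 and comes back at 8.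

Step 1. The crystal batch may not be in the photoreactive head-to-tail packing, or conversion may stop as the lattice degrades during irradiation. The fallback builds the cyclobutane from a ferulic acid derivative of the 4-O-sulfonyl type, expected to stack head-to-tail in the crystal. Commercial (E)-ferulic acid F4 would be tosylated (TsCl, aq. NaOH) to (E)-3-methoxy-4-(tosyloxy)cinnamic acid F5. Solid-state irradiation should give (1α,2α,3β,4β)-2,4-bis[3-methoxy-4-(tosyloxy)phenyl]cyclobutane-1,3-dicarboxylic acid F6. Hydrolysis of the sulfonates (KOH, MeOH/H2O, reflux) should give (1α,2α,3β,4β)-2,4-bis(4-hydroxy-3-methoxyphenyl)cyclobutane-1,3-dicarboxylic acid F7. O-Methylation of the two phenols (Me2SO4, aq. NaOH, then NaOH at reflux to cleave any methyl ester, then acid) should give 2. This fallback uses no numbered compound of the route: it sets out from commercial F4 in place of 1 and comes back at 2.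

**Further compounds**
F1 | step 4 | N-(but-3-en-1-yl)acrylamide | C=CCCNC(=O)C=C
F2 | step 4 | 5,6-dihydropyridin-2(1H)-one | O=C1C=CCCN1
F3 | step 3 | (1α,2α,3β,4β)-N1,N3-di(but-3-en-1-yl)-N1,N3-bis(3-chloropropanoyl)-2,4-bis(3,4-dimethoxyphenyl)cyclobutane-1,3-dicarboxamide | COc1ccc([C@H]2[C@H](C(=O)N(CCC=C)C(=O)CCCl)[C@H](c3ccc(OC)c(OC)c3)[C@H]2C(=O)N(CCC=C)C(=O)CCCl)cc1OC
F4 | step 1 | (E)-ferulic acid (commercial input) | COc1cc(/C=C/C(=O)O)ccc1O
F5 | step 1 | (E)-3-methoxy-4-(tosyloxy)cinnamic acid | COc1cc(/C=C/C(=O)O)ccc1OS(=O)(=O)c1ccc(C)cc1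
F6 | step 1 | (1α,2α,3β,4β)-2,4-bis[3-methoxy-4-(tosyloxy)phenyl]cyclobutane-1,3-dicarboxylic acid | Cc1ccc(S(=O)(=O)Oc2ccc([C@H]3[C@H](C(=O)O)[C@H](c4ccc(OS(=O)(=O)c5ccc(C)cc5)c(OC)c4)[C@H]3C(=O)O)cc2OC)cc1
F7 | step 1 | (1α,2α,3β,4β)-2,4-bis(4-hydroxy-3-methoxyphenyl)cyclobutane-1,3-dicarboxylic acid | Oc1ccc([C@H]2[C@H](C(=O)O)[C@H](c3ccc(O)c(OC)c3)[C@H]2C(=O)O)cc1OC
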